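Start from the slow part: in the summer run target fades over days, from 41% at 0.333 d to 2% at 4.00 d, while electrophile goes from 30% to 24%.

| setting | summer | dusk | flask |
|---|---|---|---|
| electrophile | 0.070 M | 0.11 M | 0.050 M |
| nucleophile | 0.045 M | 0.045 M | 0.0450 M |
| free base | 0.075 M | 0.075 M | 0.0750 M |
| remark | run made earlier | run made earlier |  |
| time |  |  | 4.0 d |

| run | time / d | electrophile / % | target / % |
|---|---|---|---|
| summer | 0.333 | 30 | 41 |
| summer | 0.500 | 31 | 39 |
| summer | 0.833 | 24 | 27 |
| summer | 1.67 | 23 | 13 |
| summer | 2.50 | 23 | 5 |
| summer | 4.00 | 24 | 2 |
| dusk | 0.333 | 51 | 29 |
| dusk | 0.500 | 46 | 21 |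
| dusk | 0.833 | 46 | 13 |
| dusk | 1.67 | 45 | 5 |
| dusk | 2.50 | 42 | 2 |
| dusk | 4.00 | 44 | 1 |

(scatter of a reading: 2 percentage points)

- percent here means electrophile units held: one side product counts as two
- what is said of acid set free includes idle adduct
- the earlier runs were read with a standard deviation of 2 percentage points
- candidate steps: electrophile + nucleophile -> acid set free + target; nucleophile + acid set free <-> protonated nucleophile; acid set free + free base <-> salt of the base; acid set free + free base <-> idle adduct; target -> over-reaction product; electrophile + target -> side product
- the earlier runs do not show how much of nucleophile is bound; that part of a forecast is a guess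

1. part of the electrophile that has reacted at 4.0 d
2. share of the unused nucleophile that is free and not bound as protonated nucleophile, at 4.0 d

Here is the quick number. Take each nucleophile to make one target, and let each target end as over-reaction product, or as side product by taking one more electrophile. Then replace the mean electrophile a target meets by the plateau [E]end, and write S for the side product:

S = [E]start − [N]start − [E]end

S = [N]start · σ[E]end / (1 + σ[E]end)

Read the plateaus from the last readings: 0.0163 M in summer and 0.0480 M in dusk. These give 14.6 M⁻¹ and 12.6 M⁻¹. Take their mean, 13.6 M⁻¹, as σ, the split constant (a selectivity factor): the odds of side product against over-reaction product per molar electrophile.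

Solve both lines for the flask:

[E]end = 0.00315 M, so c = 93.7%

These runs show nothing of fr, so I guess it high, with more free base charged than nucleophile.

Your forecast reads 95% and 60%, with “most of the nucleophile is probably free”. The flask gives 95.0% and 99.7%.

    electrophile + nucleophile → acid set free + target (k = 54.2 M⁻¹ h⁻¹)
    nucleophile + acid set free ⇌ protonated nucleophile, settled at all times (K = 238 M⁻¹)
    acid set free + free base ⇌ salt of the base, settled at all times (K = 1.10 × 10⁵ M⁻¹)
    acid set free + free base ⇌ idle adduct, settled at all times (K = 3800 M⁻¹)
    target → over-reaction product (k = 0.0358 h⁻¹)
    electrophile + target → side product (k = 0.488 M⁻¹ h⁻¹)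

In the flask, the coupling of electrophile with nucleophile ran early, the nucleophile half-life by that step being 0.47 h at 0.0147 d, and by 0.400 d target stood at 63.1% with nucleophile at 1.12% of its charge. Target went on to over-reaction product, 23.4% at 0.400 d and 82.4% at 4.00 d, while electrophile fell from 8.51% to 4.97%, which puts my c 1.3 percentage points low. Carry σ to the neighbouring flask with 0.018 M of nucleophile: the two lines give 0.0271 M, or 54.3% of the charge. That flask held 53.8% electrophile at 4.00 d.

(The earlier runs and the new flask were computed with constants of no real substance, and the scatter is random.)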